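| setting | north | north-east | Monday's | Friday's |
|---|---|---|---|---|
| starting material | 0.80 M | 0.80 M | 0.80 M | 0.80 M |
| protic impurity | 0.0074 M | 0.018 M | 0.0160 M | 0.00500 M |
| free catalyst | 1.1 mol% | 1.1 mol% | 1.1 mol% | 1.1 mol% |
| temperature | 50 °C | 72 °C |  |  |
| remark | run made earlier | run made earlier | at 40 °C until 5.0 min, from then on at 80 °C | at 80 °C throughout |
| time |  |  | 15 min | 4.0 min |
north run (percent of the starting material charged)

| time / min | target / % |
|---|---|
| 0.667 | 6 |
| 1.33 | 14 |
| 2.00 | 20 |
| 2.50 | 25 |
| 3.00 | 31 |
| 4.00 | 36 |
| 5.00 | 45 |

north-east run (percent of the starting material charged)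

| time / s | target / % |
|---|---|
| 10.0 | 8 |
| 12.0 | 9 |
| 15.0 | 14 |
| 25.0 | 19 |
| 40.0 | 29 |
| 60.0 | 47 |
| 90.0 | 53 |

(scatter of a reading: 2 percentage points)

* the winner by amount of target, in percent of the starting material charged; "neither" if no more than 2 percentage points parts them (Monday's / Friday's / neither)
* how much target is there at the end, in percent of the starting material charged: Monday's
* how much target is there at the end, in percent of the starting material charged: Friday's

- If the loss of starting material is first order, the north run's last reading gives 0.120 min⁻¹ at 50 °C, and the north-east run's gives 0.503 min⁻¹ at 72 °C; both are readings with their scatter, and they differ in impurity too, which I set aside.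
- An Arrhenius line through them has 60.6 kJ mol⁻¹, so I carry 0.0582 min⁻¹: the cold constant, the pseudo-first-order constant for loss of starting material at 40 °C with the catalyst at its charge. The same line gives 0.812 min⁻¹ at 80 °C.
- From above: if each protic impurity takes one starting material, target stops at 98.0 % in Monday's and 99.4 % in Friday's.
- From below, I let the hot stage run no faster than the north-east run and count no other loss. Monday's, with 74.8 % left at the change of temperature, gets 97.5 %, and Friday's gets 86.0 %.
- Tightening Friday's with the hot constant, I reckon 95.5 %, and I put Monday's ahead, near its ceiling.
- The forecast says Monday's, with 99.5 % and 96 %, on the ground that “Monday's stays high either way”. Its Monday's figure stands above my ceiling, and its Friday's figure stands inside my bracket.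
- The flasks give neither: Monday's 93.7 %, below my floor, and Friday's 93.3 %, inside the bracket.

    starting material + free catalyst → catalyst intermediate (k = 7.19 M⁻¹ min⁻¹, Ea = 67.0 kJ mol⁻¹)
    catalyst intermediate → free catalyst + target (k = 19.9 min⁻¹, Ea = 74.0 kJ mol⁻¹)
    2 starting material → self-condensation product (k = 0.00246 M⁻¹ min⁻¹, Ea = 77.0 kJ mol⁻¹)
    starting material + protic impurity → quenched substrate (k = 0.295 M⁻¹ min⁻¹, Ea = 70.0 kJ mol⁻¹)
    (constants at 40 °C)

- The cold constant gives 74.8 % of starting material in Monday's at 5.00 min, against 75.2 % in the flask at 5.00 min; for the same flask read at 4.0 min it gives 79.2 %, against 79.6 %, so watch that early reading. At the start of Monday's, starting material goes through the free catalyst 16 times as fast as into self-condensation product, and this momentary ratio of the two rates reads 20 at 5.41 min. At 15.0 min Monday's holds 4.31 % of self-condensation product, in percent of the starting material charged.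

The readings were computed from invented constants; scatter was added.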